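## Retrosynthetic overview

1. The C5–C6 (sp3–sp2) bond is made last, by electroreductive nickel coupling of a (Z)-β-iodo enoate with the O–CH2 carbon of an (R)-α-alkyl-γ-butyrolactone, which serves as a masked γ-iodo acid.
2. The (Z)-iodo enoate comes from copper-catalysed anti-carbomagnesiation/iodination of propargyl alcohol with the homoprenyl Grignard reagent, then oxidation to the acid and methylation.
3. The furylpropyl arm comes from B-alkyl Suzuki coupling of 3-bromofuran with the hydroborated (R)-α-allyl lactone.
4. The stereocentre comes from invertive allylcuprate displacement of the triflate of (S)-α-hydroxy-γ-butyrolactone (derived from L-malic acid).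
5. Rings: none is built. The furan is bought, and the lactone ring of the chiral starting material is opened in the final step.

Assumption: (S)-3-hydroxyoxolan-2-one is bought as the enantiopure material made commercially from L-malic acid; a one-pot sequence giving one isolated product counts as one step.

## Route

Step 1
Reactants: 1 (3S)-3-hydroxyoxolan-2-one
Product: 2 (3S)-2-oxooxolan-3-yl trifluoromethanesulfonate
Conditions: Tf2O (1.1 equiv), 2,6-lutidine (1.2 equiv), CH2Cl2, −78 → 0 °C; short silica plug, used at once
Reagents that add atoms: trifluoromethanesulfonic anhydride, O=S(=O)(OS(=O)(=O)C(F)(F)F)C(F)(F)F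
Why: O-sulfonylation of the secondary alcohol (triflate ester formation) does not touch the C–O stereocentre, so the (S) configuration of 1 is carried unchanged into 2.

Step 2
Reactants: 2 (3S)-2-oxooxolan-3-yl trifluoromethanesulfonate; 3 allylmagnesium bromide (CH2=CHCH2MgBr)
Product: 5 (3R)-3-(prop-2-en-1-yl)oxolan-2-one, via bromomagnesium diallylcuprate 4 (not isolated)
Conditions: 3 (2.2 equiv), CuBr·SMe2 (1.1 equiv), THF, −78 °C, 30 min; then 2, −78 °C, 1 h; aq. NH4Cl/NH3
Reagents that add atoms: none
Why: SN2 displacement of an α-carbonyl triflate by a soft Gilman-type cuprate (stereospecific cuprate substitution) goes with Walden inversion and without carbonyl addition at −78 °C, so the (S) C–O centre of 2 becomes the (R) C–C centre of 5.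

Step 3
Reactants: 5 (3R)-3-(prop-2-en-1-yl)oxolan-2-one; 6 3-bromofuran
Product: 8 (3R)-3-[3-(furan-3-yl)propyl]oxolan-2-one, via B-alkyl-9-BBN adduct 7 (not isolated)
Conditions: 9-BBN (1.2 equiv), THF, 0 °C → rt; then 6, Pd(dppf)Cl2 (5 mol%), aq. K3PO4, DMF, 50 °C; work-up at pH 3 to re-close any opened lactone
Reagents that add atoms: none
Why: 9-BBN hydroborates the terminal alkene anti-Markovnikov without reducing the lactone, and the B-alkyl Suzuki–Miyaura coupling forms the C(sp3)–C(sp2) bond under mild base that does not epimerise the α-centre.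

Step 4
Reactants: 9 5-bromo-2-methylpent-2-ene; 10 prop-2-yn-1-ol
Product: 14 (2Z)-2-(iodomethylidene)-6-methylhept-5-en-1-ol, via (4-methylpent-3-en-1-yl)magnesium bromide 11 (not isolated), via bromomagnesium prop-2-yn-1-olate 12 (not isolated), via alkenylmagnesium alkoxide 13 (not isolated)
Conditions: 9, Mg, THF, rt; separately 10, EtMgBr (1.0 equiv), THF, 0 °C; combine with 11 (2.0 equiv), CuI (10 mol%), Et2O/THF, 0 °C → rt, 16 h; then I2, THF, −40 → 0 °C; aq. Na2S2O3
Reagents that add atoms: iodine, II
Why: Copper-catalysed anti-carbomagnesiation of the propargylic alkoxide (Duboudin–Jousseaume reaction) puts the alkyl group on C2 and magnesium on C3 cis to the CH2O group through a five-membered magnesium chelate, and iodinolysis with retention fixes the (Z)-iodoalkene; no stereocentre is formed.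

Step 5
Reactants: 14 (2Z)-2-(iodomethylidene)-6-methylhept-5-en-1-ol
Product: 15 (2Z)-2-(iodomethylidene)-6-methylhept-5-enal
Conditions: activated MnO2 (15 equiv), CH2Cl2, rt, dark, 2 h; filtered and used crude
Reagents that add atoms: none
Why: Neutral heterogeneous MnO2 oxidation is selective for the allylic alcohol and leaves the vinyl iodide, the trisubstituted alkene and the (Z) geometry intact (allylic alcohol oxidation).

Step 6
Reactants: 15 (2Z)-2-(iodomethylidene)-6-methylhept-5-enal
Product: 16 (2Z)-2-(iodomethylidene)-6-methylhept-5-enoic acid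
Conditions: NaClO2, NaH2PO4, 2-methylbut-2-ene (20 equiv), t-BuOH/H2O, 0 °C
Reagents that add atoms: sodium chlorite, [Na+].[O-]Cl=O
Why: Pinnick oxidation converts enals to acids without E/Z isomerisation, and the excess 2-methylbut-2-ene scavenges HOCl so the remote alkene is not chlorinated.

Step 7
Reactants: 16 (2Z)-2-(iodomethylidene)-6-methylhept-5-enoic acid
Product: 17 methyl (2Z)-2-(iodomethylidene)-6-methylhept-5-enoate
Conditions: MeI, K2CO3, DMF, 0 °C → rt
Reagents that add atoms: iodomethane, CI
Why: Carboxylate O-alkylation (SN2 esterification) occurs at the carboxylate oxygen only and cannot change the alkene geometry.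

Step 8
Reactants: 8 (3R)-3-[3-(furan-3-yl)propyl]oxolan-2-one; 17 methyl (2Z)-2-(iodomethylidene)-6-methylhept-5-enoate
Product: 20 (2R,5Z)-2-[3-(furan-3-yl)propyl]-6-(methoxycarbonyl)-10-methylundeca-5,9-dienoic acid, via trimethylsilyl γ-iodo ester 18 (not isolated), via trimethylsilyl ester of the target 19 (not isolated)
Conditions: (a) Me3SiCl, NaI (1.3 equiv each), 2,6-di-tert-butylpyridine (0.1 equiv), MeCN, 50 °C; (b) 17 (1.3 equiv), NiBr2(dme) (10 mol%), 4,4'-di-tert-butyl-2,2'-bipyridine (12 mol%), DMA, undivided cell, Zn anode, Ni-foam cathode, constant current, 2.2 F/mol, 20 °C; (c) aq. citric acid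
Reagents that add atoms: none
Why: Proposed new method: ring-opening cross-electrophile alkenylation of a γ-butyrolactone, in which Me3SiI (from Me3SiCl/NaI) silylates the lactone carbonyl and iodide opens the ring by SN2 attack at the unhindered O–CH2 carbon to give silyl γ-iodo ester 18 with the α-stereocentre untouched; cathodically generated zerovalent nickel inserts into the C–I bond of 17 with retention of the (Z) geometry, monovalent nickel abstracts iodine from 18, the primary radical is captured at nickel, and reductive elimination from trivalent nickel forms C5–C6 while the Zn anode supplies the electrons, and aqueous work-up cleaves the silyl ester to the free acid; the closest known reaction types are the nickel-catalysed (electro)reductive cross-electrophile coupling of alkyl iodides with alkenyl halides and the iodide-mediated ring-opening cross-electrophile coupling of epoxides, but the alkyl C–O bond of a lactone has not been used as the electrophile.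

## Compound list

1 | (3S)-3-hydroxyoxolan-2-one [(S)-α-hydroxy-γ-butyrolactone] | O[C@H]1CCOC1=O | starting material
2 | (3S)-2-oxooxolan-3-yl trifluoromethanesulfonate | FC(F)(F)S(=O)(=O)O[C@H]1CCOC1=O | intermediate
3 | allylmagnesium bromide | C=CC[Mg]Br | starting material
4 | bromomagnesium diallylcuprate | C=CC[Cu-]CC=C.[Mg+2].[Br-] | intermediate (not isolated)
5 | (3R)-3-(prop-2-en-1-yl)oxolan-2-one | O=C1OCC[C@H]1CC=C | intermediate
6 | 3-bromofuran | Brc1ccoc1 | starting material
7 | (3R)-3-[3-(9-borabicyclo[3.3.1]nonan-9-yl)propyl]oxolan-2-one | O=C1OCC[C@H]1CCCB1C2CCCC1CCC2 | intermediate (not isolated)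
8 | (3R)-3-[3-(furan-3-yl)propyl]oxolan-2-one | O=C1OCC[C@H]1CCCc1ccoc1 | intermediate
9 | 5-bromo-2-methylpent-2-ene | CC(C)=CCCBr | starting material
10 | prop-2-yn-1-ol | C#CCO | starting material
11 | (4-methylpent-3-en-1-yl)magnesium bromide | CC(C)=CCC[Mg]Br | intermediate (not isolated)
12 | bromomagnesium prop-2-yn-1-olate | C#CCO[Mg]Br | intermediate (not isolated)
13 | bromomagnesium (2Z)-2-[(bromomagnesio)methylidene]-6-methylhept-5-en-1-olate | Br[Mg]OC/C(=C\[Mg]Br)CCC=C(C)C | intermediate (not isolated)
14 | (2Z)-2-(iodomethylidene)-6-methylhept-5-en-1-ol | OC/C(=C\I)CCC=C(C)C | intermediate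
15 | (2Z)-2-(iodomethylidene)-6-methylhept-5-enal | O=C/C(=C\I)CCC=C(C)C | intermediate
16 | (2Z)-2-(iodomethylidene)-6-methylhept-5-enoic acid | OC(=O)/C(=C\I)CCC=C(C)C | intermediate
17 | methyl (2Z)-2-(iodomethylidene)-6-methylhept-5-enoate | COC(=O)/C(=C\I)CCC=C(C)C | intermediate
18 | trimethylsilyl (2R)-2-[3-(furan-3-yl)propyl]-4-iodobutanoate | C[Si](C)(C)OC(=O)[C@@H](CCI)CCCc1ccoc1 | intermediate (not isolated)
19 | trimethylsilyl (2R,5Z)-2-[3-(furan-3-yl)propyl]-6-(methoxycarbonyl)-10-methylundeca-5,9-dienoate | COC(=O)/C(=C\CC[C@@H](CCCc1ccoc1)C(=O)O[Si](C)(C)C)CCC=C(C)C | intermediate (not isolated)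
20 | (2R,5Z)-2-[3-(furan-3-yl)propyl]-6-(methoxycarbonyl)-10-methylundeca-5,9-dienoic acid | COC(=O)/C(=C\CC[C@@H](CCCc1ccoc1)C(=O)O)CCC=C(C)C | target

## Step count and risks

Total steps: 8. Longest linear sequence: 5 (steps 4, 5, 6, 7, 8); the other branch is 4 (steps 1, 2, 3, 8).

**Step 8 (the proposed new step).** Risks are acid damage to the furan or the remote alkene during Me3SiI opening, slow re-lactonisation of 18, and partial Z-to-E leakage at the alkenylnickel stage. The fallback uses known chemistry and replaces the radical electroreductive coupling by a two-electron organozinc coupling. It sets out from 18, prepared as in stage (a). Activated Zn dust with LiCl in THF inserts into the C–I bond to give {(3R)-6-(furan-3-yl)-3-[(trimethylsilyloxy)carbonyl]hexyl}zinc iodide F1. Pd(PPh3)4-catalysed Negishi coupling of F1 with 17 retains the (Z) geometry and comes back to the route at 19, which gives 20 on the same aqueous work-up.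

**Step 2.** The allylcuprate may eliminate the triflate to the butenolide or attack the activated lactone carbonyl, and any electron-transfer pathway would erode the inversion. The fallback installs the whole side chain in one stereospecific sp3–sp3 coupling and bypasses 5 and step 3. It sets out from 2 and 6. Bromine–lithium exchange on 6 (n-BuLi, THF, −78 °C) gives furan-3-yllithium F2. Opening of oxetane with BF3·OEt2 gives 3-(furan-3-yl)propan-1-ol F3. CBr4/PPh3 gives 3-(3-bromopropyl)furan F4, and Mg in THF gives [3-(furan-3-yl)propyl]magnesium bromide F5. F5 and 2 with ZnCl2 (10 mol%) in THF at 0 °C couple through a triorganozincate with inversion, the established reactivity of α-hydroxy ester triflates, and the route is rejoined at 8.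

**Step 4.** Anti-carbomagnesiation is best documented for methyl, allyl and aryl Grignard reagents; a primary alkyl reagent may add sluggishly and give low conversion. The fallback builds the (Z)-alkenyl electrophile by chelation-controlled enol sulfonylation and not by alkyne carbometalation. It sets out from 9. Alkylation of dimethyl malonate (NaH, DMF) gives dimethyl 2-(4-methylpent-3-en-1-yl)propanedioate F6. Krapcho demethoxycarbonylation (LiCl, wet DMSO, 150 °C) gives methyl 6-methylhept-5-enoate F7. Formylation (LiN(iPr)2, HCO2Me, THF, −78 °C) gives methyl 2-formyl-6-methylhept-5-enoate F8. Tosylation of the lithium-chelated enolate (TsCl, TMEDA, LiCl) gives methyl (2Z)-6-methyl-2-{[(4-methylbenzenesulfonyl)oxy]methylidene}hept-5-enoate F9. F9 takes the place of 17 in step 8, and the route is rejoined at 19.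

Further compounds

F1 | step 8 | {(3R)-6-(furan-3-yl)-3-[(trimethylsilyloxy)carbonyl]hexyl}zinc iodide | C[Si](C)(C)OC(=O)[C@@H](CC[Zn]I)CCCc1ccoc1
F2 | step 2 | furan-3-yllithium | [Li]c1ccoc1
F3 | step 2 | 3-(furan-3-yl)propan-1-ol | OCCCc1ccoc1
F4 | step 2 | 3-(3-bromopropyl)furan | BrCCCc1ccoc1
F5 | step 2 | [3-(furan-3-yl)propyl]magnesium bromide | Br[Mg]CCCc1ccoc1
F6 | step 4 | dimethyl 2-(4-methylpent-3-en-1-yl)propanedioate | COC(=O)C(CCC=C(C)C)C(=O)OC
F7 | step 4 | methyl 6-methylhept-5-enoate | COC(=O)CCCC=C(C)C
F8 | step 4 | methyl 2-formyl-6-methylhept-5-enoate | COC(=O)C(C=O)CCC=C(C)C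
F9 | step 4 | methyl (2Z)-6-methyl-2-{[(4-methylbenzenesulfonyl)oxy]methylidene}hept-5-enoate | COC(=O)/C(=C\OS(=O)(=O)c1ccc(C)cc1)CCC=C(C)C
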